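The rate constants stand for no real mixture.

The grey flask is charged with more solid than the violet one, by a factor of 8.33, and you want to know whether that moves the share of L among L, E and J.

| flask | G | Q | time |
|---|---|---|---|
| violet | 0.060 mM | 0.0100 mM | 25 s |
| red | 0.15 mM | 0.0100 mM | 25 s |
| grey | 0.50 mM | 0.0100 mM | 25 s |

    D ⇌ L (K1 = 0.55, k1 = 0.092 s⁻¹)
    L ⇌ E (K2 = 0.59, k2 = 0.047 s⁻¹)
    E ⇌ J (K3 = 1.6, k3 = 0.047 s⁻¹)
    J ⇌ D (k4 = 0.31 s⁻¹)
    G ⇌ D, rate k5*(cs5 - [D]) while solid is left; crystals form when [D] > cs5 (cs5 = 0.082 mM, k5 = 0.045 s⁻¹)
    D + Q → D.Q (k6 = 2000 L mol⁻¹ s⁻¹)
    D ⇌ Z (K7 = 0.36, k7 = 0.017 s⁻¹)

- G is a solid; its amount is given per volume of the solution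
- at the start none of G is in solution
- "hardly changes" means that all values lie within two and a half points (for a concentration: within two and a half percent of the largest)
- run time (violet): 25 s

* share of L in all that became L or E or J for violet, red, grey, in this order
* the shape of the row from first to last (falls all the way / rises, then falls / hardly changes / rises all the way / falls, then rises)

Let us keep the books in fractions of the charge. Whatever leaves the solid enters as D, and D, L, E and J form a closed ring through steps 1 to 4. The constant of step 4 is built so that the ring closes. Every step of the ring has one species on its left, so its equilibrium proportions contain no concentration. Against a weight of one for D, L stands at 0.550, E at 0.325 and J at 0.519. Z, off to the side, stands at 0.36.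

From these weights I take the ring share, the fraction of L among L, E and J when each step of the ring stands at equilibrium: 39.5%. No charge enters it, so I commit to that one figure for violet, red and grey, and to a row that hardly changes. The relaxation of E and J by step 3 has a half-life of 9.08 s, shorter than the run of 25 s. That is 2.75 half-lives of one step, though, so I hold the figure as an estimate for the asked time and not as a state the ring has reached.

One entry remains. Q is the limiting reagent of step 6, charged in less than the G of violet, so D.Q has a ceiling of 16.7% of the violet charge. Take violet with its solid dissolved and D.Q at that ceiling. The remaining 83.3% is divided among weights that sum to 2.75. That puts D at 30.3%, L at 16.6%, E at 9.82%, J at 15.7% and Z at 10.9%, and the books close.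

The forecast, from a stepwise integration, gives 40%, 39.7% and 39.7%, with the shape hardly changes. Of red and grey it says “these two runs are identical”. My figure is lower than its red value, and it comes from the constants with no integration.

The flasks give 39.9%, 39.7% and 39.7%, and the shape is hardly changes. The forward half-life of J by step 4 alone, 2.2 s in violet, is short against the 25 s of the run, and the ring share lies 0.40 percentage points below violet and 0.20 points below grey, where G still stands at 85.6% of the charge after 25.0 s and E over D reads 0.190, lower than the weight of 0.325. In violet after 250 s, with Q down to 0.0109% of its own charge, L stands at 16.6% of the G charged, E at 9.82% and J at 15.7%.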